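## Retrosynthetic overview

1. The α-methylene-γ-lactone is closed last, together with unmasking of the C9 ketone, from the ten-membered hydroxy tert-butyl ester 22; the 2-methylbutanoate is installed early and carried through.
2. Key step: the carbocycle is closed at C6–C7 by a CrCl2-mediated intramolecular 2-(alkoxycarbonyl)allylation of the α-acyloxy aldehyde 20. This forms the ring and sets C6 and C7 in one operation, replacing the usual ring-closing metathesis and late acylation.
3. Aldehyde 20 comes from aldehyde 15 (Baylis–Hillman reaction, SN2′ bromination); 15 comes from the (S)-acid 10 by Meldrum's acid homologation (C7, C8), ketalisation and Fukuyama reduction.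
4. Acid 10 comes from geraniol (C1–C6, C9, C10 and both methyls): Sharpless epoxidation and inverting hydrolysis set C4 and C5, then esterification, SeO2 oxidation and Ru–H8-BINAP hydrogenation set C10.
5. Ring order: ten-membered carbocycle (step 15), then lactone (step 16).

Assumption: locants follow the target skeleton (ring C1–C10 with C4 = C(OH)CH3, C5 = CH–O-acyl, C6 = lactone CH–O, C7 = ring-fusion CH, C9 = C=O, C10 = CHCH3; C11–C13 = C(=CH2)–C(=O)); the target is then 4R,5S,6R,7R,10S with a (2S)-2-methylbutanoate.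

## Route

Step 1
Reactants: 1 geraniol
Product: 2 (2S,3S)-2,3-epoxygeraniol
Conditions: Ti(OiPr)4 (5 mol%), L-(+)-diethyl tartrate (6 mol%), t-BuOOH, 4 Å MS, CH2Cl2, −20 °C
Reagents that add atoms: tert-butyl hydroperoxide CC(C)(C)OO
Why: Sharpless asymmetric epoxidation touches only the allylic alcohol alkene, and L-(+)-tartrate delivers oxygen to the face that gives the (2S,3S)-epoxide (future C5 and C4).

Step 2
Reactants: 2 (2S,3S)-2,3-epoxygeraniol
Product: 3 PMB ether of 2
Conditions: NaH, 4-methoxybenzyl chloride, Bu4NI (cat.), THF/DMF, 0 °C → rt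
Reagents that add atoms: 4-methoxybenzyl chloride COc1ccc(CCl)cc1
Why: Williamson etherification of the primary alkoxide protects the future C6 oxygen without touching either epoxide stereocentre.

Step 3
Reactants: 3 PMB ether
Product: 4 (2S,3R)-diol
Conditions: HClO4 (5 mol%), THF/H2O (3:1), 0 °C → rt
Reagents that add atoms: water O
Why: acid-catalysed epoxide hydrolysis in which water opens the protonated trisubstituted epoxide at the tertiary carbon with inversion (sets C4 as R) while the C5–O bond and its S configuration stay intact.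

Step 4
Reactants: 4 (2S,3R)-diol; 5 (S)-2-methylbutanoic acid
Product: 6 C5 (2S)-2-methylbutanoate
Conditions: DCC, DMAP (10 mol%), CH2Cl2, 0 °C → rt
Reagents that add atoms: none
Why: Steglich esterification acylates the only reactive (secondary) hydroxyl, the tertiary C4–OH being inert, and the α-stereocentre of the acid is not epimerised at 0 °C.

Step 5
Reactants: 6 C5 (2S)-2-methylbutanoate
Product: 7 (E)-allylic alcohol (C9–OH)
Conditions: SeO2 (0.3 equiv), t-BuOOH (3 equiv), salicylic acid (10 mol%), CH2Cl2, rt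
Reagents that add atoms: tert-butyl hydroperoxide CC(C)(C)OO (oxygen relayed by the SeO2 catalyst)
Why: Sharpless–Umbreit allylic oxidation (ene reaction then [2,3]-shift) hydroxylates selectively the (E)-methyl group of the isopropylidene terminus.

Step 6
Reactants: 7 (E)-allylic alcohol
Product: 9 (E)-2-methyl-2-enoic acid, via enal 8 (not isolated)
Conditions: TEMPO (10 mol%), PhI(OAc)2 (1.1 equiv), CH2Cl2, rt; then NaClO2, NaH2PO4, 2-methyl-2-butene, t-BuOH/H2O, 0 °C → rt
Reagents that add atoms: sodium chlorite [Na+].[O-]Cl=O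
Why: TEMPO/PhI(OAc)2 oxidises only the primary allylic alcohol and the Pinnick oxidation converts the enal into the acid without changing the alkene geometry.

Step 7
Reactants: 9 (E)-2-methyl-2-enoic acid
Product: 10 (2S)-2-methyl acid
Conditions: Ru(OAc)2[(S)-H8-BINAP] (1 mol%), H2 (4 atm), MeOH, rt
Reagents that add atoms: none
Why: carboxylate-directed asymmetric hydrogenation of a tiglic-acid-type substrate, where the (S)-ligand gives the (S)-2-methyl acid (as tiglic acid gives (S)-2-methylbutanoic acid) and so sets C10.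

Step 8
Reactants: 10 (2S)-2-methyl acid; 11 Meldrum's acid
Product: 13 β-keto S-ethyl thioester, via acyl Meldrum's acid 12 (not isolated)
Conditions: DCC, DMAP, CH2Cl2, 0 °C → rt; then EtSH, toluene, 80 °C (sealed)
Reagents that add atoms: ethanethiol CCS
Why: C-acylation of Meldrum's acid followed by thermolysis to the acylketene and capture by the thiol adds C8 and C7, and C10 is not enolised because the acidic site lies between the two carbonyls.

Step 9
Reactants: 13 β-keto S-ethyl thioester
Product: 14 dioxolane thioester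
Conditions: TMSOCH2CH2OTMS (2 equiv), TMSOTf (5 mol%), CH2Cl2, −78 → −20 °C; aq. citric acid work-up
Reagents that add atoms: 1,2-bis(trimethylsilyloxy)ethane C[Si](C)(C)OCCO[Si](C)(C)C
Why: Noyori ketalisation masks the C9 ketone at low temperature without epimerising C10, which removes the acidic C8–H and the competing ketone electrophile from the later steps.

Step 10
Reactants: 14 dioxolane thioester
Product: 15 aldehyde (C7)
Conditions: Et3SiH (3 equiv), Pd/C (10 wt% palladium on carbon), acetone, rt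
Reagents that add atoms: none
Why: Fukuyama reduction converts the thioester into the aldehyde chemoselectively, leaving the carboxylic ester, PMB ether and ketal untouched.

Step 11
Reactants: 15 aldehyde; 16 tert-butyl acrylate
Product: 17 Baylis–Hillman adduct (C7 epimers)
Conditions: tert-butyl acrylate (5 equiv), DABCO (1 equiv), 1,4-dioxane/H2O (1:1), rt, 4 d
Reagents that add atoms: none
Why: Morita–Baylis–Hillman reaction attaches C11–C13; the new C7 carbinol is an inconsequential epimer mixture because it is erased in step 12.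

Step 12
Reactants: 17 Baylis–Hillman adduct
Product: 18 (Z)-allylic bromide
Conditions: NBS, Me2S, CH2Cl2, 0 °C → rt
Reagents that add atoms: N-bromosuccinimide O=C1CCC(=O)N1Br
Why: Corey–Kim-type activation of the secondary allylic alcohol and SN2′ delivery of bromide gives the thermodynamically favoured (Z)-2-(bromomethyl)enoate, while the hindered tertiary C4–OH does not react.

Step 13
Reactants: 18 (Z)-allylic bromide
Product: 19 primary alcohol (C6–OH)
Conditions: DDQ (1.3 equiv), CH2Cl2/pH 7 buffer (10:1), 0 °C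
Reagents that add atoms: none
Why: oxidative PMB cleavage under neutral buffered conditions frees C6–OH without acyl migration from C5 and without touching the bromide, ketal or tert-butyl ester.

Step 14
Reactants: 19 primary alcohol
Product: 20 α-acyloxy aldehyde
Conditions: Dess–Martin periodinane, NaHCO3, CH2Cl2, 0 °C → rt; used at once
Reagents that add atoms: none
Why: buffered Dess–Martin oxidation gives the sensitive α-acyloxy aldehyde without epimerising C5.

Step 15
Reactants: 20 α-acyloxy aldehyde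
Product: 22 ten-membered hydroxy tert-butyl ester (6R,7R), via allylchromium dichloride 21 (not isolated)
Conditions: CrCl2 (8 equiv), THF/DMF (4:1), 0.002 M, syringe-pump addition over 12 h, rt; aq. NH4Cl work-up
Reagents that add atoms: none
Why: Nozaki–Hiyama–Kishi-type (chromium Barbier) allylation, the established closure for ten-membered germacranolide rings, in which divalent chromium converts the bromide into allylchromium 21 whose γ-carbon (C7) adds only to the C6 aldehyde through a chair-like six-centre transition state; the tether spanning the two pseudo-equatorial sites gives the anti C6–OH/C7 relationship, and the ring constraint (as in closures of the analogous 4,5-epoxy seco-aldehydes) rather than the Felkin–Anh preference is expected to give the 5,6-threo sense, which is the accepted stereochemical risk.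

Step 16
Reactants: 22 ten-membered hydroxy tert-butyl ester
Product: 25 target CNP0144277.6, via hydroxy acid 23 (not isolated), via lactone ketal 24 (not isolated)
Conditions: CF3CO2H/CH2Cl2 (1:3), 0 °C → rt; then H2O (20 equiv), rt
Reagents that add atoms: water O
Why: acidolysis of the tert-butyl ester, lactonisation of the γ-hydroxy acid by acyl substitution (retention at C6, trans-fused lactone) and ketal hydrolysis to the C9 ketone occur in one pot with no new stereocentre, and the C4–OH is protected from ionisation by the adjacent acyloxy group.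

## Compound list

1 | geraniol, (2E)-3,7-dimethylocta-2,6-dien-1-ol | CC(C)=CCC/C(C)=C/CO | starting material
2 | [(2S,3S)-3-methyl-3-(4-methylpent-3-en-1-yl)oxiran-2-yl]methanol | OC[C@@H]1O[C@@]1(C)CCC=C(C)C | intermediate
3 | (2S,3S)-2-{[(4-methoxybenzyl)oxy]methyl}-3-methyl-3-(4-methylpent-3-en-1-yl)oxirane | COc1ccc(COC[C@@H]2O[C@@]2(C)CCC=C(C)C)cc1 | intermediate
4 | (2S,3R)-1-[(4-methoxybenzyl)oxy]-3,7-dimethyloct-6-ene-2,3-diol | CC(C)=CCC[C@@](C)(O)[C@H](COCc1ccc(OC)cc1)O | intermediate
5 | (S)-2-methylbutanoic acid | CC[C@H](C)C(=O)O | starting material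
6 | (2S,3R)-3-hydroxy-1-[(4-methoxybenzyl)oxy]-3,7-dimethyloct-6-en-2-yl (2S)-2-methylbutanoate | CC(C)=CCC[C@@](C)(O)[C@H](COCc1ccc(OC)cc1)OC(=O)[C@@H](C)CC | intermediate
7 | (2S,3R,6E)-3,8-dihydroxy-1-[(4-methoxybenzyl)oxy]-3,7-dimethyloct-6-en-2-yl (2S)-2-methylbutanoate | OC/C(C)=C/CC[C@@](C)(O)[C@H](COCc1ccc(OC)cc1)OC(=O)[C@@H](C)CC | intermediate
8 | (2S,3R,6E)-3-hydroxy-1-[(4-methoxybenzyl)oxy]-3,7-dimethyl-8-oxooct-6-en-2-yl (2S)-2-methylbutanoate | O=C/C(C)=C/CC[C@@](C)(O)[C@H](COCc1ccc(OC)cc1)OC(=O)[C@@H](C)CC | intermediate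
9 | (2E,6R,7S)-6-hydroxy-8-[(4-methoxybenzyl)oxy]-2,6-dimethyl-7-{[(2S)-2-methylbutanoyl]oxy}oct-2-enoic acid | OC(=O)/C(C)=C/CC[C@@](C)(O)[C@H](COCc1ccc(OC)cc1)OC(=O)[C@@H](C)CC | intermediate
10 | (2S,6R,7S)-6-hydroxy-8-[(4-methoxybenzyl)oxy]-2,6-dimethyl-7-{[(2S)-2-methylbutanoyl]oxy}octanoic acid | OC(=O)[C@@H](C)CCC[C@@](C)(O)[C@H](COCc1ccc(OC)cc1)OC(=O)[C@@H](C)CC | intermediate
11 | Meldrum's acid, 2,2-dimethyl-1,3-dioxane-4,6-dione | CC1(C)OC(=O)CC(=O)O1 | starting material
12 | 5-[(2S,6R,7S)-6-hydroxy-8-[(4-methoxybenzyl)oxy]-2,6-dimethyl-7-{[(2S)-2-methylbutanoyl]oxy}octanoyl]-2,2-dimethyl-1,3-dioxane-4,6-dione (drawn as keto tautomer) | CC1(C)OC(=O)C(C(=O)[C@@H](C)CCC[C@@](C)(O)[C@H](COCc2ccc(OC)cc2)OC(=O)[C@@H](C)CC)C(=O)O1 | intermediate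
13 | S-ethyl (4S,8R,9S)-8-hydroxy-10-[(4-methoxybenzyl)oxy]-4,8-dimethyl-9-{[(2S)-2-methylbutanoyl]oxy}-3-oxodecanethioate | CCSC(=O)CC(=O)[C@@H](C)CCC[C@@](C)(O)[C@H](COCc1ccc(OC)cc1)OC(=O)[C@@H](C)CC | intermediate
14 | S-ethyl 2-{2-[(2S,6R,7S)-6-hydroxy-8-[(4-methoxybenzyl)oxy]-6-methyl-7-{[(2S)-2-methylbutanoyl]oxy}octan-2-yl]-1,3-dioxolan-2-yl}ethanethioate | CCSC(=O)CC1(OCCO1)[C@@H](C)CCC[C@@](C)(O)[C@H](COCc2ccc(OC)cc2)OC(=O)[C@@H](C)CC | intermediate
15 | 2-{2-[(2S,6R,7S)-6-hydroxy-8-[(4-methoxybenzyl)oxy]-6-methyl-7-{[(2S)-2-methylbutanoyl]oxy}octan-2-yl]-1,3-dioxolan-2-yl}acetaldehyde | O=CCC1(OCCO1)[C@@H](C)CCC[C@@](C)(O)[C@H](COCc2ccc(OC)cc2)OC(=O)[C@@H](C)CC | intermediate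
16 | tert-butyl acrylate | C=CC(=O)OC(C)(C)C | starting material
17 | tert-butyl 3-hydroxy-4-{2-[(2S,6R,7S)-6-hydroxy-8-[(4-methoxybenzyl)oxy]-6-methyl-7-{[(2S)-2-methylbutanoyl]oxy}octan-2-yl]-1,3-dioxolan-2-yl}-2-methylidenebutanoate (both carbinol epimers, centre not specified) | C=C(C(=O)OC(C)(C)C)C(O)CC1(OCCO1)[C@@H](C)CCC[C@@](C)(O)[C@H](COCc2ccc(OC)cc2)OC(=O)[C@@H](C)CC | intermediate
18 | tert-butyl (2Z)-2-(bromomethyl)-4-{2-[(2S,6R,7S)-6-hydroxy-8-[(4-methoxybenzyl)oxy]-6-methyl-7-{[(2S)-2-methylbutanoyl]oxy}octan-2-yl]-1,3-dioxolan-2-yl}but-2-enoate | BrC/C(C(=O)OC(C)(C)C)=C\CC1(OCCO1)[C@@H](C)CCC[C@@](C)(O)[C@H](COCc2ccc(OC)cc2)OC(=O)[C@@H](C)CC | intermediate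
19 | tert-butyl (2Z)-2-(bromomethyl)-4-{2-[(2S,6R,7S)-6,8-dihydroxy-6-methyl-7-{[(2S)-2-methylbutanoyl]oxy}octan-2-yl]-1,3-dioxolan-2-yl}but-2-enoate | BrC/C(C(=O)OC(C)(C)C)=C\CC1(OCCO1)[C@@H](C)CCC[C@@](C)(O)[C@H](CO)OC(=O)[C@@H](C)CC | intermediate
20 | tert-butyl (2Z)-2-(bromomethyl)-4-{2-[(2S,6R,7R)-6-hydroxy-6-methyl-7-{[(2S)-2-methylbutanoyl]oxy}-8-oxooctan-2-yl]-1,3-dioxolan-2-yl}but-2-enoate | BrC/C(C(=O)OC(C)(C)C)=C\CC1(OCCO1)[C@@H](C)CCC[C@@](C)(O)[C@H](C=O)OC(=O)[C@@H](C)CC | intermediate
21 | allylchromium dichloride formed from 20 (C13–Cr form drawn; allyl geometry fluxional, not specified) | Cl[Cr](Cl)CC(C(=O)OC(C)(C)C)=CCC1(OCCO1)[C@@H](C)CCC[C@@](C)(O)[C@H](C=O)OC(=O)[C@@H](C)CC | intermediate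
22 | tert-butyl 2-[(6S,10R,11S,12R,13R)-10,12-dihydroxy-6,10-dimethyl-11-{[(2S)-2-methylbutanoyl]oxy}-1,4-dioxaspiro[4.9]tetradecan-13-yl]prop-2-enoate | C=C(C(=O)OC(C)(C)C)[C@H]1CC2(OCCO2)[C@@H](C)CCC[C@@](C)(O)[C@@H](OC(=O)[C@@H](C)CC)[C@@H]1O | intermediate
23 | 2-[(6S,10R,11S,12R,13R)-10,12-dihydroxy-6,10-dimethyl-11-{[(2S)-2-methylbutanoyl]oxy}-1,4-dioxaspiro[4.9]tetradecan-13-yl]prop-2-enoic acid | C=C(C(=O)O)[C@H]1CC2(OCCO2)[C@@H](C)CCC[C@@](C)(O)[C@@H](OC(=O)[C@@H](C)CC)[C@@H]1O | intermediate
24 | C9 ethylene ketal (1,3-dioxolane) of 25, same configuration | C=C1C(=O)O[C@@H]2[C@@H]1CC3(OCCO3)[C@@H](C)CCC[C@@](C)(O)[C@H]2OC(=O)[C@@H](C)CC | intermediate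
25 | (3aR,6S,10R,11S,11aR)-10-hydroxy-6,10-dimethyl-3-methylidene-2,5-dioxododecahydrocyclodeca[b]furan-11-yl (2S)-2-methylbutanoate | C=C1C(=O)O[C@@H]2[C@@H]1CC(=O)[C@@H](C)CCC[C@@](C)(O)[C@H]2OC(=O)[C@@H](C)CC | target

## Summary and risks

Total step count: 16. Longest linear sequence: 16 steps (geraniol 1 → 25).

The three steps most likely to fail:

Step 15 (macrocyclisation; facial sense at C6 and yield). The fallback sets out from aldehyde 20 and rejoins the route at 25. If the closure follows the acyclic preferences instead (Felkin–Anh attack on the α-acyloxy aldehyde combined with syn addition of the (Z)-allylmetal), it gives the C6-epimeric hydroxy ester F1, which still has the correct C7. The lactone is then closed by alkylation with inversion instead of acylation with retention. MsCl/Et3N in CH2Cl2 gives the methanesulfonate F2. CF3CO2H/H2O removes the tert-butyl ester and the dioxolane to give the keto acid mesylate F3. NaHCO3 in DMF at 40 °C then lets the carboxylate displace the mesylate (5-exo-tet SN2, inversion at C6) to give 25.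

Step 11 (Baylis–Hillman reaction; slow with tert-butyl acrylate, and the β-ketal aldehyde can undergo E1cB ring opening during days with amine base). The fallback sets out from aldehyde 15 and rejoins at 17. It is an amine-free vinylalumination: tert-butyl propiolate is hydroaluminated with i-Bu2AlH and N-methylmorpholine N-oxide in THF at 0 °C, and the resulting α-(tert-butoxycarbonyl)vinylalane (3 equiv, one consumed by the tertiary OH) adds to 15 within hours to give the same adduct 17.

Step 5 (SeO2 allylic oxidation; moderate conversion and over-oxidation). The fallback sets out from ester 6 and rejoins at enal 8. Cross-metathesis with methacrolein (10 equiv) and the second-generation Hoveyda–Grubbs catalyst (5 mol%) in CH2Cl2 at 40 °C exchanges the isopropylidene terminus for the (E)-2-methyl enal. Enal 8 is then isolated and taken into the chlorite half of step 6.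

## Further compounds

F1 | step 15 | tert-butyl 2-[(6S,10R,11S,12S,13R)-10,12-dihydroxy-6,10-dimethyl-11-{[(2S)-2-methylbutanoyl]oxy}-1,4-dioxaspiro[4.9]tetradecan-13-yl]prop-2-enoate (C6 epimer of 22 in target numbering) | C=C(C(=O)OC(C)(C)C)[C@H]1CC2(OCCO2)[C@@H](C)CCC[C@@](C)(O)[C@@H](OC(=O)[C@@H](C)CC)[C@H]1O
F2 | step 15 | 12-O-methanesulfonate of F1 | C=C(C(=O)OC(C)(C)C)[C@H]1CC2(OCCO2)[C@@H](C)CCC[C@@](C)(O)[C@@H](OC(=O)[C@@H](C)CC)[C@H]1OS(C)(=O)=O
F3 | step 15 | keto acid mesylate from F2 (tert-butyl ester and dioxolane removed, configuration unchanged) | C=C(C(=O)O)[C@H]1CC(=O)[C@@H](C)CCC[C@@](C)(O)[C@@H](OC(=O)[C@@H](C)CC)[C@H]1OS(C)(=O)=O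
F0 | step 11 | none | none
F0 | step 5 | none | none
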